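## The problem

The target 21 is a γ-lactone (ring A, O1–C2(=O)–C3–C4–C5) with an acetoxy group at C4, a 2-methylprop-1-enyl group at C5 and, at C3, an exocyclic E-alkene leading into a ten-carbon chain (C1'–C10', counted from the exocyclic CH). The chain carries an acetoxy carbinol at C3', an E-alkene C4'=C5', a Z-alkene C8'=C9' and a primary allylic benzoate at C10'. No rings have to be fused; the task is to join a small, densely functionalised ring to a polyene chain through an alkene of defined geometry. Of the three stereocentres, C4 (S) and C5 (R) are trans neighbours on ring A and can be taken together from the chiral pool. C3' (R) is insulated from the ring by the sp2 carbon C1' and the methylene C2', so the ring cannot control it and a reagent or catalyst must. Three groups are fragile: the C4 acetate is allylic to the conjugated C3=C1' alkene (SN2' displacement, elimination towards a furan); the C3' acetate is β to the C2' methylene, the vinylogous α-position of the lactone (E1cB to a triene); and the C10' benzoate is a primary allylic ester that low-valent metals and strong Lewis acids ionise and alkoxides cleave. Enolate chemistry must therefore be finished before either acetate is in place, and the closing steps must be neither strongly basic nor strongly acidic. Two features invite a short solution. First, the C3' oxygen is δ to the C2 carbonyl through the C3=C1' alkene (O=C2–C3=C1'–C2'–C3'–O), so C2'–C3' is a vinylogous aldol bond, and cutting it leaves an α-methyl enal whose carbons are the oxidised skeleton of nerol. Second, C2–C5 with the isobutenyl CH are C1–C5 of 2-deoxy-D-ribose, whose C3 (S) and C4 (R) become C4 (S) and C5 (R) of the target unchanged.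

## Retrosynthesis

**21 ⇒ 20 ⇒ 19.** The first cut removes the two acetyl groups of 21 (the O–acyl bonds at C4 and C3') to give diol 20, and behind it the C4 silyl ether 19. The acetates go on last because neither would survive the enolate chemistry that builds the skeleton: a C4 acetate sits β to the lactone enolate carbon and would be expelled, and both carry acidic α-protons. The benzoate is carried from the start, since nothing in the route should disturb it and a late benzoylation would have to tell a primary from two secondary alcohols. Precursor 19 differs from the target only in protecting groups. The forward steps must cleave one secondary silyl ether without base and acetylate two secondary allylic alcohols mildly.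

**19 ⇒ 13 + 17.** Cutting C2'–C3' of 19 in the vinylogous aldol sense gives silyl dienolate 13 and enal 17. The neighbouring cuts are weaker. Cutting C3=C1' (aldol condensation of the enolate of 6 with a C3'-oxygenated aldehyde) needs C3' made first in a separate asymmetric step and gives E/Z mixtures on dehydration. Cutting C1'–C2' calls for a halomethylene lactone and a metal-mediated coupling that an allylic benzoate does not tolerate. The chosen cut divides the twenty skeletal carbons into two halves of ten, creates C3' in the bond-forming step and returns the C3=C1' alkene to conjugation as a consequence of the addition. It asks the forward reaction for attack through the terminal carbon of the dienolate, E geometry at C3=C1', catalyst control of the enal face, and a promoter mild enough to spare the benzoate and the C4 silyl ether.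

**13 ⇒ 11 ⇒ 9 ⇒ 6 + 7.** Dienolate 13 is the O-silylated extended enolate 12 of α-ethylidene lactone 11 (enol O–Si bond cut; γ-deprotonation forward). Lactone 11 arises by dehydration of aldol 9 through mesylate 10, and 9 from the lithium enolate 8 of lactone 6 and acetaldehyde 7 (C3–C1' bond cut). The two carbons come from the simplest electrophile available. The two stereocentres formed in the aldol are destroyed again, and the E/Z ratio of 11 does not matter because both isomers give the same dienolate. The forward steps must outrun β-elimination of the C4 silyloxy group from the enolates, which is a matter of low temperature and, for 13, of a non-aqueous isolation.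

**6 ⇒ 5 ⇒ 4 ⇒ 3 ⇒ 2 ⇒ 1.** The isobutenyl alkene of 6 is cut in the Wittig sense to aldehyde 5, the oxidation product of primary alcohol 4. Alcohol 4 comes from bis-silyl ether 3 by selective cleavage of the primary silyl ether, 3 from lactone diol 2, and 2 by oxidation of 2-deoxy-D-ribose 1. Building C4 and C5 by asymmetric dihydroxylation of a dienoate would require the less electron-rich of two alkenes to react; the sugar supplies both centres in the right absolute and relative configuration. The price is one protecting-group adjustment. The olefination must be run cold because 5 is an α-acyloxy aldehyde with a β-leaving group.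

**17 ⇒ 16 ⇒ 15 ⇒ 14.** Enal 17 is the oxidation product of allylic alcohol 16, which comes from neryl benzoate 15 by allylic oxidation of the E-methyl group of the terminal alkene, and 15 from nerol 14. The Z-alkene C8'=C9' and the whole chain are bought with the starting material; assembling a trisubstituted Z-alkene by olefination would be longer and less selective. The forward oxidation must choose the distal alkene over the one deactivated by the benzoyloxymethyl group, and the E-methyl over the Z-methyl. Both are established preferences of selenium-based allylic oxidation.

## Roads not taken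

**Alternative 1:** carbonylative closure of ring A.
- **Cut:** the carbonyl carbon C2 is removed from ring A (bonds C3–C2 and C2–O1), leaving the acyclic E-iodoalkene diol A1 with iodine on C3 and free hydroxyls on C4 and C5.
- **Forward key step:** Pd(PPh3)4 (zerovalent palladium) inserts into the C3–I bond, CO inserts, and the C5 hydroxyl captures the acylpalladium to give the E-alkylidene hydroxy lactone A2.
- **Merits:** the alkene geometry passes stereospecifically from A1 to A2, so E is secured by construction. On this point the road is better than the chosen plan, which relies on a conformational preference of the dienolate. Five-membered closure through O5 should also win clearly over four-membered closure through O4.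
- **Weak points:** A1 is the whole molecule less one carbon. All three stereocentres and a trisubstituted iodoalkene of fixed geometry must be assembled in open-chain form, with no obvious chiral-pool source for C4 and C5. The benzoate cannot be carried, because zerovalent palladium ionises primary allylic esters, so C3' and C10' travel as silyl ethers. From A2 the end game needs four steps: acetylation of C4, double desilylation, selective benzoylation of the primary alcohol, and acetylation of C3'.
- **Comparison:** the chosen plan sets against the better geometric control a convergent union of two ten-carbon halves, C3' created in the same step, both ring centres from a sugar, and an end game of two steps.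

**Alternative 2:** alkenylation at C5 under acetoxonium control.
- **Cut:** the C5–alkenyl bond.
- **Forward key step:** BF3·OEt2 ionises the C5 acetate of diacetoxy lactone A3, the C4 acetate bridges to an acetoxonium ion, and potassium (2-methylprop-1-enyl)trifluoroborate A4 delivers its alkenyl group to C5 from the face opposite the bridge, giving A5.
- **Merits:** the trans relation of C4 and C5 would be enforced by neighbouring-group participation and is the relation the target needs. The C4 acetate is in place early, and the base-sensitive aldehyde 5 with its Wittig reaction is avoided. In these respects the road is gentler than the chosen one.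
- **Weak points:** the cation at C5 is flanked by an ester oxygen (O1 is acylated by C2), a poor donor, so a forceful Lewis acid is needed. In A3 the C4 acetate is itself allylic to the conjugated alkene and competes as a leaving group, and elimination across C4–C5 towards an aromatic furan is an easy exit. The C3' silyl ether is allylic and the chain carries acid-sensitive trisubstituted alkenes. Alkenyltrifluoroborate additions to lactone-derived cations of this kind have little close backing. The step addresses only C5: C3' and the chain still have to be attached beforehand, and A5 needs three further steps (double desilylation, selective benzoylation, acetylation).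
- **Comparison:** the chosen plan also places one step on a new substrate, but that step solves the stereocentre the ring cannot control and joins the two halves at once.

**Alternative 3:** nickel-catalysed cross-electrophile coupling at the allylic methylene.
- **Cut:** the C1'–C2' bond.
- **Forward key step:** E-bromomethylene lactone A6 and the N-hydroxyphthalimide ester A7 of the β-silyloxy acid couple under NiBr2(CH3OCH2CH2OCH3), 4,4'-di-tert-butyl-2,2'-bipyridine and Zn with loss of CO2, giving the tris-silyl ether A8.
- **Merits:** the road is convergent. The alkene geometry is carried in from A6, and C3' is fixed in A7 beforehand by auxiliary-controlled acetate aldol chemistry. This is more certain than catalyst control on an untried dienolate and is a real advantage over the chosen plan.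
- **Weak points:** after decarboxylation the C2' radical and the derived alkylnickel species carry a silyloxy group on the neighbouring carbon C3' and can β-eliminate it. A6 is a β-bromoacrylate that can take up the radical by addition–elimination with loss of geometry, and it has an allylic silyloxy group exposed to the reducing metal. Low-valent nickel and Zn would ionise an allylic benzoate, so A8 needs global desilylation, selective primary benzoylation and bis-acetylation (three steps). A7 itself costs about five steps from an enal of the type of 17.
- **Comparison:** the chosen plan reaches 19 from the two building blocks in one catalytic step that forms the bond and the stereocentre together, and finishes in two steps. It pays for this with less certain control of C3' and of the alkene geometry.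

Key step: step 12

Assumption: the (R,R)-enantiomer of the bisphosphoramide catalyst is taken to expose the Re face of the silicon-bound enal to the dienolate (Re-face attack corresponds to 3'R). If the sense is the reverse, the (S,S)-enantiomer is used and nothing else in the route changes.

## Route

Step 1
Reactants: 1 2-deoxy-D-ribose
Product: 2 2-deoxy-D-ribono-1,4-lactone, (4S,5R)-4-hydroxy-5-(hydroxymethyl)oxolan-2-one
Conditions: Br2, H2O, rt, dark; Ag2CO3 to neutrality, filtration
Reagents that add atoms: none
Why: Bromine-water oxidation of the aldose hemiacetal to the aldonolactone; the 1,4-lactone is the stable ring size and no stereocentre is touched, so sugar C3 (S) and C4 (R) become lactone C4 (S) and C5 (R).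

Step 2
Reactants: 2 2-deoxy-D-ribono-1,4-lactone
Product: 3 (4S,5R)-4-(tert-butyldimethylsilyloxy)-5-[(tert-butyldimethylsilyloxy)methyl]oxolan-2-one
Conditions: TBSCl (2.5 equiv), imidazole, DMF, rt
Reagents that add atoms: tert-butyldimethylsilyl chloride (TBSCl), C[Si](C)(Cl)C(C)(C)C
Why: Imidazole-mediated silylation of both hydroxyl groups, a standard protection; no stereocentre is involved.

Step 3
Reactants: 3 bis-silyl ether
Product: 4 (4S,5R)-4-(tert-butyldimethylsilyloxy)-5-(hydroxymethyl)oxolan-2-one
Conditions: CF3CO2H/H2O/THF (1:1:4), 0 °C
Reagents that add atoms: none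
Why: Acid-catalysed silyl ether hydrolysis is governed by steric access, so the primary ether should cleave well before the secondary one, as in the selective 5'-desilylation of bis-silylated 2'-deoxynucleosides; the γ-lactone tolerates cold aqueous acid.

Step 4
Reactants: 4 primary alcohol
Product: 5 (2S,3S)-3-(tert-butyldimethylsilyloxy)-5-oxooxolane-2-carbaldehyde
Conditions: Dess–Martin periodinane, CH2Cl2, 0 °C to rt; crude aldehyde used at once
Reagents that add atoms: none
Why: Dess–Martin oxidation is neutral and non-enolising, which should keep the configuration at the aldehyde-bearing carbon and leave the β-silyloxy group in place; the descriptor changes to 2S only because the formyl group outranks the ring carbon.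

Step 5
Reactants: 5 aldehyde
Product: 6 (4S,5R)-4-(tert-butyldimethylsilyloxy)-5-(2-methylprop-1-en-1-yl)oxolan-2-one
Conditions: i-PrPPh3I, n-BuLi, THF, 0 °C; then 5, −78 °C to 0 °C
Reagents that add atoms: isopropyltriphenylphosphonium iodide, CC(C)[P+](c1ccccc1)(c1ccccc1)c1ccccc1.[I-]
Why: Wittig olefination with the non-stabilised isopropylidene ylide; at −78 °C the ylide should add to the aldehyde far faster than to the lactone carbonyl, as in olefinations of γ-lactone carbaldehydes, and no alkene geometry arises because the new terminus carries two methyl groups.

Step 6
Reactants: 6 isobutenyl lactone; 7 acetaldehyde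
Product: 9 (3S,4S,5R)-4-(tert-butyldimethylsilyloxy)-3-(1-hydroxyethyl)-5-(2-methylprop-1-en-1-yl)oxolan-2-one as a mixture of carbinol epimers, via lithium enolate 8 (not isolated)
Conditions: LiN(i-Pr)2, THF, −78 °C; MeCHO, −78 °C; AcOH quench at −78 °C
Reagents that add atoms: none
Why: Directed aldol addition of the lactone lithium enolate at −78 °C, where β-elimination of the C4 silyloxy group is slow; the aldehyde should enter trans to the silyloxy group, and both new stereocentres are erased in step 7.

Step 7
Reactants: 9 aldol adduct
Product: 11 (3E,4S,5R)-4-(tert-butyldimethylsilyloxy)-3-ethylidene-5-(2-methylprop-1-en-1-yl)oxolan-2-one (E isomer drawn; any Z isomer is carried on), via mesylate 10 (not isolated)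
Conditions: MsCl, Et3N, CH2Cl2, 0 °C; then DBU, 0 °C to rt
Reagents that add atoms: none
Why: Mesylation followed by E1cB elimination completes the aldol condensation; the exocyclic mesylate is a far better leaving group than the ring silyloxy group, and both alkene isomers lead to the same dienolate.

Step 8
Reactants: 11 α-ethylidene lactone
Product: 13 tert-butyl{[(4S,5R)-4-(tert-butyldimethylsilyloxy)-3-ethenyl-5-(2-methylprop-1-en-1-yl)-4,5-dihydrofuran-2-yl]oxy}dimethylsilane, via lithium dienolate 12 (not isolated)
Conditions: LiN(i-Pr)2, DMPU, THF, −78 °C; TBSCl, −78 °C to 0 °C; pentane, filtration, no aqueous work-up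
Reagents that add atoms: tert-butyldimethylsilyl chloride (TBSCl), C[Si](C)(Cl)C(C)(C)C
Why: γ-Deprotonation of the alkylidene lactone and O-silylation of the extended enolate is the standard preparation of ester silyl dienolates; the ketene acetal geometry is fixed by the ring and C4 and C5 are not touched.

Step 9
Reactants: 14 nerol
Product: 15 neryl benzoate, (2Z)-3,7-dimethylocta-2,6-dien-1-yl benzoate
Conditions: BzCl, pyridine, DMAP (cat.), CH2Cl2, 0 °C to rt
Reagents that add atoms: benzoyl chloride, O=C(Cl)c1ccccc1
Why: DMAP-catalysed acylation of a primary allylic alcohol; the Z-alkene is not affected.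

Step 10
Reactants: 15 neryl benzoate
Product: 16 (2Z,6E)-8-hydroxy-3,7-dimethylocta-2,6-dien-1-yl benzoate
Conditions: SeO2 (cat.), t-BuOOH, salicylic acid (cat.), CH2Cl2, rt
Reagents that add atoms: tert-butyl hydroperoxide, CC(C)(C)OO; SeO2, O=[Se]=O (catalytic carrier of the oxygen atom)
Why: SeO2 allylic oxidation (ene reaction, then [2,3]-sigmatropic shift) should select the more electron-rich distal alkene and its E-methyl group, while the alkene bearing the benzoyloxymethyl group is deactivated.

Step 11
Reactants: 16 allylic alcohol
Product: 17 (2Z,6E)-3,7-dimethyl-8-oxoocta-2,6-dien-1-yl benzoate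
Conditions: MnO2, CH2Cl2, rt
Reagents that add atoms: none
Why: MnO2 oxidises allylic alcohols to enals selectively and without change of alkene geometry; any enal already formed in step 10 converges on the same product.

Step 12
Reactants: 13 silyl dienolate; 17 enal
Product: 19 (2Z,6E,8R)-8-hydroxy-3,7-dimethyl-10-[(3E,4S,5R)-4-(tert-butyldimethylsilyloxy)-5-(2-methylprop-1-en-1-yl)-2-oxooxolan-3-ylidene]deca-2,6-dien-1-yl benzoate, via trichlorosilyl ether 18 (not isolated)
Conditions: 13 (1.3 equiv), SiCl4 (1.1 equiv), (R,R)-bisphosphoramide (5 mol %), i-Pr2NEt (10 mol %), CH2Cl2, −78 °C; then aq. NaHCO3/KF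
Reagents that add atoms: none
Why: The bisphosphoramide (two N,N'-dimethyl-1,1'-binaphthyl-2,2'-diamine-derived phosphoramide units joined by an N,N'-dimethylpentane-1,5-diamine linker) binds SiCl4 and expels chloride, giving a chiral phosphoramide-bound trichlorosilyl cation that activates the carbonyl of 17; dienolate 13 adds through its terminal vinyl carbon (C2') in an open transition state, chloride removes the enol silyl group as TBSCl, and trichlorosilyl ether 18 is hydrolysed on work-up. The closest known reaction type is the SiCl4/chiral phosphoramide vinylogous Mukaiyama aldol addition of ester-derived silyl dienolates, α-substituted ones included, to conjugated aldehydes. No ring is closed. The new stereocentre C3' is set by the catalyst alone, the (R,R)-enantiomer being chosen to open the Re face of the enal, which gives 3'R; C4 and C5 are too far from the reacting terminus to help or to be disturbed. Attack at the terminal carbon and not at C3 is required and is secured because C3 is fully substituted and flanked by two silyloxy-bearing carbons, whereas the terminal CH2 is unhindered and carries the larger HOMO coefficient. The E geometry of the regenerated C3=C1' alkene is required and should follow from reaction through the s-trans diene conformer, in which the vinyl terminus avoids the in-plane silyloxy group on C2. 1,2-Addition is expected because the α-methyl, β-alkyl enal is a poor conjugate acceptor and cannot enolise, and catalytic i-Pr2NEt removes traces of HCl that could ionise the allylic C4 silyloxy group or the C10' benzoate.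

Step 13
Reactants: 19 vinylogous aldol product
Product: 20 (2Z,6E,8R)-8-hydroxy-10-[(3E,4S,5R)-4-hydroxy-5-(2-methylprop-1-en-1-yl)-2-oxooxolan-3-ylidene]-3,7-dimethyldeca-2,6-dien-1-yl benzoate
Conditions: HF·pyridine, pyridine, THF, 0 °C to rt
Reagents that add atoms: none
Why: Buffered HF·pyridine cleaves the secondary silyl ether without a basic fluoride source, so the benzoate, the lactone and the base-sensitive C2' methylene should be spared; no stereocentre is touched.

Step 14
Reactants: 20 diol
Product: 21 target, (2Z,6E,8R)-8-acetoxy-10-[(3E,4S,5R)-4-acetoxy-5-(2-methylprop-1-en-1-yl)-2-oxooxolan-3-ylidene]-3,7-dimethyldeca-2,6-dien-1-yl benzoate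
Conditions: Ac2O, pyridine, DMAP (cat.), CH2Cl2, 0 °C
Reagents that add atoms: acetic anhydride, CC(=O)OC(C)=O
Why: DMAP-catalysed acetylation of both secondary allylic alcohols in one operation at 0 °C, mild enough that the allylic C4 acetate and the β-acetoxy C3' position should not eliminate; configuration is retained because only O–H bonds react.

## Compound list

1 | 2-deoxy-D-ribose (open-chain form) | O=CC[C@H](O)[C@H](O)CO | starting material
2 | 2-deoxy-D-ribono-1,4-lactone, (4S,5R)-4-hydroxy-5-(hydroxymethyl)oxolan-2-one | O=C1C[C@H](O)[C@@H](CO)O1 | intermediate
3 | (4S,5R)-4-(tert-butyldimethylsilyloxy)-5-[(tert-butyldimethylsilyloxy)methyl]oxolan-2-one | O=C1C[C@H](O[Si](C)(C)C(C)(C)C)[C@@H](CO[Si](C)(C)C(C)(C)C)O1 | intermediate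
4 | (4S,5R)-4-(tert-butyldimethylsilyloxy)-5-(hydroxymethyl)oxolan-2-one | O=C1C[C@H](O[Si](C)(C)C(C)(C)C)[C@@H](CO)O1 | intermediate
5 | (2S,3S)-3-(tert-butyldimethylsilyloxy)-5-oxooxolane-2-carbaldehyde | O=C1C[C@H](O[Si](C)(C)C(C)(C)C)[C@@H](C=O)O1 | intermediate
6 | (4S,5R)-4-(tert-butyldimethylsilyloxy)-5-(2-methylprop-1-en-1-yl)oxolan-2-one | O=C1C[C@H](O[Si](C)(C)C(C)(C)C)[C@@H](C=C(C)C)O1 | intermediate
7 | acetaldehyde | CC=O | starting material
8 | lithium (4S,5R)-4-(tert-butyldimethylsilyloxy)-5-(2-methylprop-1-en-1-yl)-4,5-dihydrofuran-2-olate (lithium enolate of 6) | [Li]OC1=C[C@H](O[Si](C)(C)C(C)(C)C)[C@@H](C=C(C)C)O1 | intermediate (not isolated)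
9 | (3S,4S,5R)-4-(tert-butyldimethylsilyloxy)-3-(1-hydroxyethyl)-5-(2-methylprop-1-en-1-yl)oxolan-2-one, carbinol epimers | O=C1[C@@H](C(C)O)[C@H](O[Si](C)(C)C(C)(C)C)[C@@H](C=C(C)C)O1 | intermediate
10 | methanesulfonate of 9 | O=C1[C@@H](C(C)OS(C)(=O)=O)[C@H](O[Si](C)(C)C(C)(C)C)[C@@H](C=C(C)C)O1 | intermediate (not isolated)
11 | (3E,4S,5R)-4-(tert-butyldimethylsilyloxy)-3-ethylidene-5-(2-methylprop-1-en-1-yl)oxolan-2-one | C/C=C1/C(=O)O[C@H](C=C(C)C)[C@H]1O[Si](C)(C)C(C)(C)C | intermediate
12 | lithium (4S,5R)-4-(tert-butyldimethylsilyloxy)-3-ethenyl-5-(2-methylprop-1-en-1-yl)-4,5-dihydrofuran-2-olate | [Li]OC1=C(C=C)[C@H](O[Si](C)(C)C(C)(C)C)[C@@H](C=C(C)C)O1 | intermediate (not isolated)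
13 | tert-butyl{[(4S,5R)-4-(tert-butyldimethylsilyloxy)-3-ethenyl-5-(2-methylprop-1-en-1-yl)-4,5-dihydrofuran-2-yl]oxy}dimethylsilane | C=CC1=C(O[Si](C)(C)C(C)(C)C)O[C@H](C=C(C)C)[C@H]1O[Si](C)(C)C(C)(C)C | intermediate
14 | nerol | CC(C)=CCC/C(C)=C\CO | starting material
15 | neryl benzoate | CC(C)=CCC/C(C)=C\COC(=O)c1ccccc1 | intermediate
16 | (2Z,6E)-8-hydroxy-3,7-dimethylocta-2,6-dien-1-yl benzoate | OC/C(C)=C/CC/C(C)=C\COC(=O)c1ccccc1 | intermediate
17 | (2Z,6E)-3,7-dimethyl-8-oxoocta-2,6-dien-1-yl benzoate | O=C/C(C)=C/CC/C(C)=C\COC(=O)c1ccccc1 | intermediate
18 | trichlorosilyl ether of 19 | Cl[Si](Cl)(Cl)O[C@H](C/C=C1/C(=O)O[C@H](C=C(C)C)[C@H]1O[Si](C)(C)C(C)(C)C)/C(C)=C/CC/C(C)=C\COC(=O)c1ccccc1 | intermediate (not isolated)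
19 | (2Z,6E,8R)-8-hydroxy-3,7-dimethyl-10-[(3E,4S,5R)-4-(tert-butyldimethylsilyloxy)-5-(2-methylprop-1-en-1-yl)-2-oxooxolan-3-ylidene]deca-2,6-dien-1-yl benzoate | O[C@H](C/C=C1/C(=O)O[C@H](C=C(C)C)[C@H]1O[Si](C)(C)C(C)(C)C)/C(C)=C/CC/C(C)=C\COC(=O)c1ccccc1 | intermediate
20 | (2Z,6E,8R)-8-hydroxy-10-[(3E,4S,5R)-4-hydroxy-5-(2-methylprop-1-en-1-yl)-2-oxooxolan-3-ylidene]-3,7-dimethyldeca-2,6-dien-1-yl benzoate | O[C@H](C/C=C1/C(=O)O[C@H](C=C(C)C)[C@H]1O)/C(C)=C/CC/C(C)=C\COC(=O)c1ccccc1 | intermediate
21 | (2Z,6E,8R)-8-acetoxy-10-[(3E,4S,5R)-4-acetoxy-5-(2-methylprop-1-en-1-yl)-2-oxooxolan-3-ylidene]-3,7-dimethyldeca-2,6-dien-1-yl benzoate (CNP0262857.1) | CC(=O)O[C@H](C/C=C1/C(=O)O[C@H](C=C(C)C)[C@H]1OC(C)=O)/C(C)=C/CC/C(C)=C\COC(=O)c1ccccc1 | target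

## Step count and risks

Total: 14 steps. Longest linear sequence: 11 steps (steps 1–8 and 12–14, from 1 to 21). The nerol branch contributes steps 9–11 before the union.

**Step 12 (key step).** The most likely failure is poor facial selectivity at the enal. The catalyst has to differentiate the faces of 17 while a hindered, fully substituted cyclic ketene acetal approaches, and any uncatalysed or HCl-promoted background addition erodes the control further. Loss of the dienolate by acid-induced elimination of the C4 silyloxy group would lower conversion. Fallback: setting out from 13 and 17, the addition is run with the achiral promoter BF3·OEt2 (CH2Cl2, −78 °C). This gives 19 together with its C3' epimer, the (8S)-alcohol F1. The mixture is oxidised with Dess–Martin periodinane to the C3' ketone, the α-methyl enone F2. F2 is reduced with catecholborane and the (S)-configured B-methyl oxazaborolidine (CBS reduction), in which the alkenyl group acts as the large substituent and the 3'R alcohol is expected. The fallback returns to the route at 19.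

**Step 8.** The lithium dienolate 12 can expel the C4 silyloxy group (E1cB towards a butenolide and on to a furan) before silylation, and the amide base can add in conjugate fashion at C1'. Fallback: setting out from 11, the silyl ether is removed with HF·pyridine to give the hydroxy lactone, (3E,4S,5R)-3-ethylidene-4-hydroxy-5-(2-methylprop-1-en-1-yl)oxolan-2-one F3. F3 is treated with LiN(i-Pr)2 (2.2 equiv) to form the alkoxide–dienolate dianion, in which an alkoxide is not a leaving group (the principle behind alkylations of β-hydroxy ester dianions). Both oxygens are then silylated with TBSCl (2.5 equiv). The fallback returns to the route at 13.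

**Step 5.** The basic, hindered ylide can deprotonate aldehyde 5 instead of adding to it, which leads to loss of the C4 silyloxy group by β-elimination or to epimerisation at the aldehyde-bearing carbon. Fallback: setting out from 5, the aldehyde is methylenated under non-basic conditions (Zn, CH2Br2, TiCl4; this reagent leaves lactones alone) to the vinyl lactone, (4S,5R)-4-(tert-butyldimethylsilyloxy)-5-ethenyloxolan-2-one F4. F4 is converted to the trisubstituted alkene by cross-metathesis with 2-methyl-2-butene and the second-generation Grubbs catalyst RuCl2(=CHPh)(PCy3)(H2IMes). The fallback returns to the route at 6.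

**Step 10.** The allylic oxidation may stall at partial conversion, over-oxidise, or attack the allylic methylenes, leaving a mixture that is costly to separate. Fallback: setting out from 15, the terminal trisubstituted alkene undergoes cross-metathesis with methacrolein using the second-generation Hoveyda–Grubbs catalyst RuCl2(=CH-C6H4-2-O-i-Pr)(H2IMes) in CH2Cl2 at 40 °C. This should give the E-enal directly, while the more hindered, electron-poorer alkene next to the benzoate stays untouched. The fallback returns to the route at 17, bypassing 16, and makes no compound outside the route (F0).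

## Further compounds

F1 | step 12 | (2Z,6E,8S)-8-hydroxy-3,7-dimethyl-10-[(3E,4S,5R)-4-(tert-butyldimethylsilyloxy)-5-(2-methylprop-1-en-1-yl)-2-oxooxolan-3-ylidene]deca-2,6-dien-1-yl benzoate (C3' epimer of 19) | O[C@@H](C/C=C1/C(=O)O[C@H](C=C(C)C)[C@H]1O[Si](C)(C)C(C)(C)C)/C(C)=C/CC/C(C)=C\COC(=O)c1ccccc1
F2 | step 12 | (2Z,6E)-3,7-dimethyl-8-oxo-10-[(3E,4S,5R)-4-(tert-butyldimethylsilyloxy)-5-(2-methylprop-1-en-1-yl)-2-oxooxolan-3-ylidene]deca-2,6-dien-1-yl benzoate | O=C(C/C=C1/C(=O)O[C@H](C=C(C)C)[C@H]1O[Si](C)(C)C(C)(C)C)/C(C)=C/CC/C(C)=C\COC(=O)c1ccccc1
F3 | step 8 | (3E,4S,5R)-3-ethylidene-4-hydroxy-5-(2-methylprop-1-en-1-yl)oxolan-2-one | C/C=C1/C(=O)O[C@H](C=C(C)C)[C@H]1O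
F4 | step 5 | (4S,5R)-4-(tert-butyldimethylsilyloxy)-5-ethenyloxolan-2-one | O=C1C[C@H](O[Si](C)(C)C(C)(C)C)[C@@H](C=C)O1
F0 | step 10 | none | none
A1 | alternative 1 | E-iodoalkene diol with silyl-protected side chain | CC(C)(C)[Si](C)(C)O[C@H](C/C=C(/I)[C@H](O)[C@H](O)C=C(C)C)/C(C)=C/CC/C(C)=C\CO[Si](c1ccccc1)(c1ccccc1)C(C)(C)C
A2 | alternative 1 | E-alkylidene 4-hydroxy lactone with silyl-protected side chain | CC(C)(C)[Si](C)(C)O[C@H](C/C=C1/C(=O)O[C@H](C=C(C)C)[C@H]1O)/C(C)=C/CC/C(C)=C\CO[Si](c1ccccc1)(c1ccccc1)C(C)(C)C
A3 | alternative 2 | 4,5-diacetoxy lactone with silyl-protected side chain (C5 anomers) | CC(C)(C)[Si](C)(C)O[C@H](C/C=C1/C(=O)OC(OC(C)=O)[C@H]1OC(C)=O)/C(C)=C/CC/C(C)=C\CO[Si](c1ccccc1)(c1ccccc1)C(C)(C)C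
A4 | alternative 2 | potassium (2-methylprop-1-enyl)trifluoroborate | [K+].CC(C)=C[B-](F)(F)F
A5 | alternative 2 | 4-acetoxy 5-isobutenyl lactone with silyl-protected side chain | CC(C)(C)[Si](C)(C)O[C@H](C/C=C1/C(=O)O[C@H](C=C(C)C)[C@H]1OC(C)=O)/C(C)=C/CC/C(C)=C\CO[Si](c1ccccc1)(c1ccccc1)C(C)(C)C
A6 | alternative 3 | (3E,4S,5R)-3-(bromomethylidene)-4-(tert-butyldimethylsilyloxy)-5-(2-methylprop-1-en-1-yl)oxolan-2-one | Br/C=C1/C(=O)O[C@H](C=C(C)C)[C@H]1O[Si](C)(C)C(C)(C)C
A7 | alternative 3 | N-hydroxyphthalimide ester of the (3R)-3-silyloxy acid of the side chain | O=C(ON1C(=O)c2ccccc2C1=O)C[C@@H](O[Si](C)(C)C(C)(C)C)/C(C)=C/CC/C(C)=C\CO[Si](c3ccccc3)(c3ccccc3)C(C)(C)C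
A8 | alternative 3 | tris-silyl ether of the complete skeleton | CC(C)(C)[Si](C)(C)O[C@H](C/C=C1/C(=O)O[C@H](C=C(C)C)[C@H]1O[Si](C)(C)C(C)(C)C)/C(C)=C/CC/C(C)=C\CO[Si](c1ccccc1)(c1ccccc1)C(C)(C)C
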